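Readings and results come from a simulation for substances that don't exist; scatter was added.

The dusk run, with its solid substrate stirred in a closed flask, made single ring along a straight line after a short lag, and I wanted to know what that line was worth on the noon flask.

| flask | solid substrate | remark | time |
|---|---|---|---|
| noon | 1 M | the very flask that is asked about, followed so far |  |
| dusk | 0.67 M | run made earlier |  |
| flask | 1.0 M |  | 1.0 h |

| noon: time / min | noon: single ring / % | dusk: time / min | dusk: single ring / % |
|---|---|---|---|
| 6.00 | 0.8 | 15.0 | 3.2 |
| 12.0 | 1.9 | 30.0 | 8.0 |
| 20.0 | 3.4 | 50.0 | 14.4 |
| 25.0 | 4.3 | 60.0 | 17.5 |

(standard deviation of a reading: 0.3 percentage points)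

* how much single ring there is at 1.0 h, in percent of the solid substrate charged
* the change that raises the amount of single ring at 1.0 h, in percent of the solid substrate charged most ("none" if none brings more than 2 percentage points) (ash / maple / none)
* amount of single ring at 1.0 h, in percent of the solid substrate charged, after ash

- ash: doubling the dissolution coefficient of the solid substrate, all else as stated
- maple: doubling the solubility of the solid substrate, all else as stated

- solid, in amounts per volume of the solution: solid substrate
- at the start none of the solid substrate is in solution

From the first to the last dusk reading I took the steady making rate, the rise of c(single ring) per minute in moles per litre, not in percent of the charge, a pseudo-zero-order rate of 0.00213 M min⁻¹, and the line met zero at a lag of 4.93 min. Carried to the noon run, this gave 4.27% at 25.0 min, where the reading was 4.3%. Dusk stayed straight up to 60.0 min with less solid charged, and the lag was a small correction, so I reckoned 11.7% at 1.0 h; the line gave me no figure for ash or maple, so I committed to none.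

The forecast gave 11.5%, chose maple and put ash at 12%, reading the loading this way: “The rate's independence of loading suggests the reaction, not dissolution, limits it”.

The flask gave 12.1%, and maple was best with a gain of 9.2 percentage points, while ash gained 5.1 points and reached 17.3%.

    2 starting material → open dimer (k = 0.00630 L mol⁻¹ s⁻¹)
    starting material → single ring (k = 9.20 × 10⁻⁴ s⁻¹)
    starting material + open dimer → open trimer (k = 3.40 × 10⁻⁴ L mol⁻¹ s⁻¹)
    solid substrate ⇌ starting material, rate k4*(cs4 - [starting material]) while solid is left; crystals form when [starting material] > cs4 (solubility = 0.110 M, k = 8.60 × 10⁻⁴ s⁻¹)
    open dimer → ring dimer (k = 0.0110 s⁻¹)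

In the flask, starting material stood at 4.08% at 0.500 h and 4.11% at 1.00 h, which is 0.0411 M, less than the solubility of 0.11 M. Read at 40 min, the same flask should hold 7.47% by the same rate and lag, and it held 7.60% of single ring, with starting material at 4.11%.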